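The oxolane ring (O1, C2 bearing the dienyl chain, C3 bearing OH, C4 the ring CH2, C5 bearing CH3) hides an aldol pattern, O1–C5–C4–C3(OH): C5 is an acetaldehyde-derived oxocarbenium carbon and C3–C4 an enolate. A Petasis–Ferrier rearrangement exploits this. Its precursor is a 2-methyl-5-methylidene-1,3-dioxolane, assembled from L-serine-derived O-benzylglyceric acid, acetaldehyde and a titanium methylidene, which looks nothing like an oxolane. i-Bu3Al turns it in one operation into the 2,5-cis-oxolan-3-ol by closing C4–C5 and reducing C3. Mitsunobu inversion at C3, chain extension to an enal and a Horner–Wadsworth–Emmons union with an isocoumarin phosphonate complete the target.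

Key step: step 4

Remark on the chemistry: the hydride transfer in step 4 is assumed to occur on the ring face opposite the two cis substituents (all-cis alcohol), which is why C3 is inverted in step 5. The acetal centre of 5 and 6 is erased in step 4, so its epimer ratio is immaterial.

Step 1
Reactants: 1 O-benzyl-L-serine
Product: 2 (2S)-3-(benzyloxy)-2-hydroxypropanoic acid
Conditions: NaNO2, 1 M aq H2SO4, 0 °C → rt
Reagents that add atoms: water, O
Why: Diazotisation of an α-amino acid: the carboxylate displaces the diazonium group to an α-lactone that water opens, so two inversions give the (S)-hydroxy acid with net retention.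

Step 2
Reactants: 2 (2S)-3-(benzyloxy)-2-hydroxypropanoic acid; 3 acetaldehyde
Product: 5 (2S,5S)-5-[(benzyloxy)methyl]-2-methyl-1,3-dioxolan-4-one, via bis-silyl derivative 4 (not isolated)
Conditions: (Me3Si)2NH, TMSCl (cat.), CH2Cl2, reflux, then evaporation; 3, TMSOTf (5 mol %), CH2Cl2, −78 °C
Reagents that add atoms: hexamethyldisilazane, C[Si](C)(C)N[Si](C)(C)C (silyl groups of 4 only)
Why: Silylation followed by TMSOTf-catalysed acetalisation of the bis-silyl derivative with the aldehyde at low temperature should give mainly the cis-dioxolanone, the C5 substituent steering the new acetal centre.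

Step 3
Reactants: 5 (2S,5S)-5-[(benzyloxy)methyl]-2-methyl-1,3-dioxolan-4-one
Product: 6 (2S,4S)-4-[(benzyloxy)methyl]-2-methyl-5-methylidene-1,3-dioxolane
Conditions: Cp2TiMe2 (2.5 equiv), toluene, 65 °C, dark; filtration through basic alumina
Reagents that add atoms: dimethyltitanocene (Cp2TiMe2), [Ti+4].[CH3-].[CH3-].c1cc[cH-]c1.c1cc[cH-]c1
Why: Carbonyl methylenation of the lactone by the titanium methylidene formed on heating ([2+2] addition and cycloreversion), a non-basic process that leaves both stereocentres and the acetal intact.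

Step 4
Reactants: 6 (2S,4S)-4-[(benzyloxy)methyl]-2-methyl-5-methylidene-1,3-dioxolane
Product: 8 (2S,3S,5R)-2-[(benzyloxy)methyl]-5-methyloxolan-3-ol, via oxolan-3-one 7 (not isolated)
Conditions: i-Bu3Al (3 equiv), toluene, −78 °C → 0 °C; aq potassium sodium tartrate
Reagents that add atoms: none
Why: Petasis–Ferrier rearrangement with in situ reduction: i-Bu3Al binds the enol-ether oxygen and cleaves the acetal C–O bond to an aluminium enolate tethered to an (E)-oxocarbenium ion, and the enolate carbon (the exocyclic methylene, future C4) attacks the oxocarbenium carbon (the former acetal carbon, future C5) in an intramolecular Mukaiyama-aldol-type step that forms the C4–C5 bond. The closest known reaction type is the triisobutylaluminium-mediated rearrangement of 4-methylene-1,3-dioxolanes to tetrahydrofuran-3-ols. The oxolane ring closes in a 5-(enolendo)-endo-trig mode, tolerated because the electrophile is a cationic oxocarbenium ion reached through an envelope transition state. C5 is set by 1,3-induction from the untouched C2 stereocentre: with the (E)-oxocarbenium ion and the benzyloxymethyl group pseudo-equatorial, CH3 and CH2OBn end up cis. C3 is set when the aluminium-bound ketone 7 takes a β-hydride from an isobutyl group on the face opposite both cis substituents, giving the all-cis alcohol. The step needs cleavage of the acetal C–O bond that releases an enolate (secured by the enol ether, the only oxygen that can leave as a stabilised enolate) and ring closure faster than hydride reduction of the oxocarbenium ion (secured by the low temperature and the intramolecular tether).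

Step 5
Reactants: 8 (2S,3S,5R)-2-[(benzyloxy)methyl]-5-methyloxolan-3-ol
Product: 9 (2S,3R,5R)-2-[(benzyloxy)methyl]-5-methyloxolan-3-yl 4-nitrobenzoate
Conditions: 4-O2NC6H4CO2H, PPh3, DIAD, toluene, 0 °C → rt
Reagents that add atoms: 4-nitrobenzoic acid, O=C(O)c1ccc(cc1)[N+](=O)[O-]
Why: Mitsunobu reaction: the alkoxyphosphonium ion is displaced by 4-nitrobenzoate in an SN2 step from the open face opposite both ring substituents, inverting C3 to the 2,3-trans configuration.

Step 6
Reactants: 9 (2S,3R,5R)-2-[(benzyloxy)methyl]-5-methyloxolan-3-yl 4-nitrobenzoate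
Product: 10 (2S,3R,5R)-2-[(benzyloxy)methyl]-5-methyloxolan-3-ol
Conditions: K2CO3 (0.2 equiv), MeOH, rt
Reagents that add atoms: none
Why: Base-catalysed transesterification (methanolysis) of the activated aryl ester frees the secondary alcohol without touching a stereocentre.

Step 7
Reactants: 10 (2S,3R,5R)-2-[(benzyloxy)methyl]-5-methyloxolan-3-ol
Product: 11 {[(2S,3R,5R)-2-[(benzyloxy)methyl]-5-methyloxolan-3-yl]oxy}(tert-butyl)dimethylsilane
Conditions: TBSCl, imidazole, DMF, rt
Reagents that add atoms: tert-butyldimethylsilyl chloride, CC(C)(C)[Si](C)(C)Cl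
Why: Silyl ether formation gives a protecting group that survives hydrogenolysis, oxidation and olefination and leaves at the end with fluoride.

Step 8
Reactants: 11 {[(2S,3R,5R)-2-[(benzyloxy)methyl]-5-methyloxolan-3-yl]oxy}(tert-butyl)dimethylsilane
Product: 12 [(2S,3R,5R)-3-{[tert-butyl(dimethyl)silyl]oxy}-5-methyloxolan-2-yl]methanol
Conditions: H2 (1 atm), 10% Pd/C, EtOAc, rt
Reagents that add atoms: none
Why: Catalytic hydrogenolysis of the benzyl ether in a non-protic solvent leaves the silyl ether in place.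

Step 9
Reactants: 12 [(2S,3R,5R)-3-{[tert-butyl(dimethyl)silyl]oxy}-5-methyloxolan-2-yl]methanol; 13 (triphenylphosphoranylidene)acetaldehyde
Product: 15 (2E)-3-[(2S,3R,5R)-3-{[tert-butyl(dimethyl)silyl]oxy}-5-methyloxolan-2-yl]prop-2-enal, via aldehyde 14 (not isolated)
Conditions: Dess–Martin periodinane, CH2Cl2, 0 °C → rt; then 13 (1.3 equiv), rt
Reagents that add atoms: none
Why: Dess–Martin oxidation followed in the same flask by Wittig olefination with the stabilised ylide, which should give the (E)-enal and spares the epimerisable α-alkoxy aldehyde from isolation.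

Step 10
Reactants: 16 methyl 2,4-dimethoxy-6-methylbenzoate
Product: 17 methyl 3-chloro-4,6-dimethoxy-2-methylbenzoate
Conditions: SO2Cl2 (1.05 equiv), CH2Cl2, 0 °C
Reagents that add atoms: sulfuryl chloride, O=S(=O)(Cl)Cl
Why: Electrophilic aromatic chlorination should go to the position para to one methoxy group and ortho to the other, next to the methyl group, because the position between the two methoxy groups is the more hindered.

Step 11
Reactants: 17 methyl 3-chloro-4,6-dimethoxy-2-methylbenzoate; 18 N-methoxy-N-methylacetamide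
Product: 19 methyl 3-chloro-4,6-dimethoxy-2-(2-oxopropyl)benzoate
Conditions: LDA (1.3 equiv), THF, −78 °C; then 18; 1 M HCl
Reagents that add atoms: none
Why: Lateral (benzylic) lithiation of the ortho-toluate and acylation with the Weinreb amide, whose chelated tetrahedral adduct prevents over-addition and releases the ketone only on work-up.

Step 12
Reactants: 19 methyl 3-chloro-4,6-dimethoxy-2-(2-oxopropyl)benzoate
Product: 21 5-chloro-6,8-dihydroxy-3-methyl-1H-isochromen-1-one, via dihydroxy keto ester 20 (not isolated)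
Conditions: BBr3 (4 equiv), CH2Cl2, −78 °C → rt; H2O
Reagents that add atoms: none
Why: Lewis-acid cleavage of both aryl methyl ethers by BBr3 and acid-promoted enol lactonisation of the keto ester (loss of methanol) should deliver the isocoumarin in one flask.

Step 13
Reactants: 21 5-chloro-6,8-dihydroxy-3-methyl-1H-isochromen-1-one
Product: 22 6,8-bis{[tert-butyl(dimethyl)silyl]oxy}-5-chloro-3-methyl-1H-isochromen-1-one
Conditions: TBSOTf (2.5 equiv), 2,6-lutidine, CH2Cl2, 0 °C → rt
Reagents that add atoms: tert-butyldimethylsilyl trifluoromethanesulfonate, CC(C)(C)[Si](C)(C)OS(=O)(=O)C(F)(F)F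
Why: Silylation of both phenols with the silyl triflate, which is reactive enough for the hydrogen-bonded peri hydroxyl.

Step 14
Reactants: 22 6,8-bis{[tert-butyl(dimethyl)silyl]oxy}-5-chloro-3-methyl-1H-isochromen-1-one
Product: 23 3-(bromomethyl)-6,8-bis{[tert-butyl(dimethyl)silyl]oxy}-5-chloro-1H-isochromen-1-one
Conditions: NBS (1.05 equiv), AIBN (cat.), PhCF3, 85 °C
Reagents that add atoms: N-bromosuccinimide, O=C1CCC(=O)N1Br
Why: Wohl–Ziegler bromination: the 3-methyl group is allylic to the enol-lactone C3=C4 bond, while ring positions C4 and C7 are shielded by the peri chlorine and the two flanking silyloxy groups.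

Step 15
Reactants: 23 3-(bromomethyl)-6,8-bis{[tert-butyl(dimethyl)silyl]oxy}-5-chloro-1H-isochromen-1-one
Product: 24 diethyl [(6,8-bis{[tert-butyl(dimethyl)silyl]oxy}-5-chloro-1-oxo-1H-isochromen-3-yl)methyl]phosphonate
Conditions: P(OEt)3 (neat), 120 °C
Reagents that add atoms: triethyl phosphite, CCOP(OCC)OCC
Why: Michaelis–Arbuzov reaction of the allylic-type bromide with triethyl phosphite.

Step 16
Reactants: 15 (2E)-3-[(2S,3R,5R)-3-{[tert-butyl(dimethyl)silyl]oxy}-5-methyloxolan-2-yl]prop-2-enal; 24 diethyl [(6,8-bis{[tert-butyl(dimethyl)silyl]oxy}-5-chloro-1-oxo-1H-isochromen-3-yl)methyl]phosphonate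
Product: 25 6,8-bis{[tert-butyl(dimethyl)silyl]oxy}-3-[(1E,3E)-4-[(2S,3R,5R)-3-{[tert-butyl(dimethyl)silyl]oxy}-5-methyloxolan-2-yl]buta-1,3-dien-1-yl]-5-chloro-1H-isochromen-1-one
Conditions: LiHMDS (1.0 equiv to 24), THF, −78 °C; then 15, −78 → 0 °C
Reagents that add atoms: none
Why: Horner–Wadsworth–Emmons olefination: the phosphonate carbanion, delocalised through the enol lactone and arene, adds to the enal and reversible addition with syn-elimination should give the new C=C as (E), completing the (E,E)-diene.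

Step 17
Reactants: 25 6,8-bis{[tert-butyl(dimethyl)silyl]oxy}-3-[(1E,3E)-4-[(2S,3R,5R)-3-{[tert-butyl(dimethyl)silyl]oxy}-5-methyloxolan-2-yl]buta-1,3-dien-1-yl]-5-chloro-1H-isochromen-1-one
Product: 26 5-chloro-6,8-dihydroxy-3-[(1E,3E)-4-[(2S,3R,5R)-3-hydroxy-5-methyloxolan-2-yl]buta-1,3-dien-1-yl]-1H-isochromen-1-one
Conditions: TBAF (4 equiv), AcOH (4 equiv), THF, 0 °C → rt
Reagents that add atoms: none
Why: Fluoride-mediated cleavage of the two aryl silyl ethers and the alkyl silyl ether, buffered with acetic acid so that the enol lactone and the dienylic ring ether meet neither strong base nor strong acid.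

Compound list
1 | O-benzyl-L-serine | N[C@@H](COCc1ccccc1)C(=O)O | starting material
2 | (2S)-3-(benzyloxy)-2-hydroxypropanoic acid | O[C@@H](COCc1ccccc1)C(=O)O | intermediate
3 | acetaldehyde | CC=O | starting material
4 | trimethylsilyl (2S)-3-(benzyloxy)-2-[(trimethylsilyl)oxy]propanoate | C[Si](C)(C)O[C@@H](COCc1ccccc1)C(=O)O[Si](C)(C)C | intermediate
5 | (2S,5S)-5-[(benzyloxy)methyl]-2-methyl-1,3-dioxolan-4-one | C[C@@H]1OC(=O)[C@H](COCc2ccccc2)O1 | intermediate
6 | (2S,4S)-4-[(benzyloxy)methyl]-2-methyl-5-methylidene-1,3-dioxolane | C[C@@H]1OC(=C)[C@H](COCc2ccccc2)O1 | intermediate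
7 | (2S,5R)-2-[(benzyloxy)methyl]-5-methyloxolan-3-one | C[C@@H]1CC(=O)[C@H](COCc2ccccc2)O1 | intermediate
8 | (2S,3S,5R)-2-[(benzyloxy)methyl]-5-methyloxolan-3-ol | C[C@@H]1C[C@H](O)[C@H](COCc2ccccc2)O1 | intermediate
9 | (2S,3R,5R)-2-[(benzyloxy)methyl]-5-methyloxolan-3-yl 4-nitrobenzoate | C[C@@H]1C[C@@H](OC(=O)c2ccc(cc2)[N+](=O)[O-])[C@H](COCc2ccccc2)O1 | intermediate
10 | (2S,3R,5R)-2-[(benzyloxy)methyl]-5-methyloxolan-3-ol | C[C@@H]1C[C@@H](O)[C@H](COCc2ccccc2)O1 | intermediate
11 | {[(2S,3R,5R)-2-[(benzyloxy)methyl]-5-methyloxolan-3-yl]oxy}(tert-butyl)dimethylsilane | C[C@@H]1C[C@@H](O[Si](C)(C)C(C)(C)C)[C@H](COCc2ccccc2)O1 | intermediate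
12 | [(2S,3R,5R)-3-{[tert-butyl(dimethyl)silyl]oxy}-5-methyloxolan-2-yl]methanol | C[C@@H]1C[C@@H](O[Si](C)(C)C(C)(C)C)[C@H](CO)O1 | intermediate
13 | (triphenylphosphoranylidene)acetaldehyde | O=CC=P(c1ccccc1)(c1ccccc1)c1ccccc1 | starting material
14 | (2R,3R,5R)-3-{[tert-butyl(dimethyl)silyl]oxy}-5-methyloxolane-2-carbaldehyde | C[C@@H]1C[C@@H](O[Si](C)(C)C(C)(C)C)[C@H](C=O)O1 | intermediate
15 | (2E)-3-[(2S,3R,5R)-3-{[tert-butyl(dimethyl)silyl]oxy}-5-methyloxolan-2-yl]prop-2-enal | C[C@@H]1C[C@@H](O[Si](C)(C)C(C)(C)C)[C@H](/C=C/C=O)O1 | intermediate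
16 | methyl 2,4-dimethoxy-6-methylbenzoate | COC(=O)c1c(C)cc(OC)cc1OC | starting material
17 | methyl 3-chloro-4,6-dimethoxy-2-methylbenzoate | COC(=O)c1c(C)c(Cl)c(OC)cc1OC | intermediate
18 | N-methoxy-N-methylacetamide | CC(=O)N(C)OC | starting material
19 | methyl 3-chloro-4,6-dimethoxy-2-(2-oxopropyl)benzoate | COC(=O)c1c(CC(C)=O)c(Cl)c(OC)cc1OC | intermediate
20 | methyl 3-chloro-4,6-dihydroxy-2-(2-oxopropyl)benzoate | COC(=O)c1c(CC(C)=O)c(Cl)c(O)cc1O | intermediate
21 | 5-chloro-6,8-dihydroxy-3-methyl-1H-isochromen-1-one | Cc1cc2c(Cl)c(O)cc(O)c2c(=O)o1 | intermediate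
22 | 6,8-bis{[tert-butyl(dimethyl)silyl]oxy}-5-chloro-3-methyl-1H-isochromen-1-one | Cc1cc2c(Cl)c(O[Si](C)(C)C(C)(C)C)cc(O[Si](C)(C)C(C)(C)C)c2c(=O)o1 | intermediate
23 | 3-(bromomethyl)-6,8-bis{[tert-butyl(dimethyl)silyl]oxy}-5-chloro-1H-isochromen-1-one | BrCc1cc2c(Cl)c(O[Si](C)(C)C(C)(C)C)cc(O[Si](C)(C)C(C)(C)C)c2c(=O)o1 | intermediate
24 | diethyl [(6,8-bis{[tert-butyl(dimethyl)silyl]oxy}-5-chloro-1-oxo-1H-isochromen-3-yl)methyl]phosphonate | CCOP(=O)(OCC)Cc1cc2c(Cl)c(O[Si](C)(C)C(C)(C)C)cc(O[Si](C)(C)C(C)(C)C)c2c(=O)o1 | intermediate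
25 | 6,8-bis{[tert-butyl(dimethyl)silyl]oxy}-3-[(1E,3E)-4-[(2S,3R,5R)-3-{[tert-butyl(dimethyl)silyl]oxy}-5-methyloxolan-2-yl]buta-1,3-dien-1-yl]-5-chloro-1H-isochromen-1-one | C[C@@H]1C[C@@H](O[Si](C)(C)C(C)(C)C)[C@H](/C=C/C=C/c2cc3c(Cl)c(O[Si](C)(C)C(C)(C)C)cc(O[Si](C)(C)C(C)(C)C)c3c(=O)o2)O1 | intermediate
26 | 5-chloro-6,8-dihydroxy-3-[(1E,3E)-4-[(2S,3R,5R)-3-hydroxy-5-methyloxolan-2-yl]buta-1,3-dien-1-yl]-1H-isochromen-1-one | C[C@@H]1C[C@@H](O)[C@H](/C=C/C=C/c2cc3c(Cl)c(O)cc(O)c3c(=O)o2)O1 | target

Total step count: 17. Longest linear sequence: 11 steps (steps 1 to 9, then 16 and 17); the isocoumarin branch is steps 10 to 15.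

Steps most likely to fail

Step 4. Hydride transfer from i-Bu3Al to the oxocarbenium ion may outrun ring closure (reductive opening of the acetal), or facial control may be incomplete in the closure or in the ketone reduction. The fallback builds the ring by C–O closure and sets C3 with an external hydride. It sets out from 2: amide coupling (MeNHOMe·HCl, EDC·HCl, HOBt, N-methylmorpholine, CH2Cl2) would give the Weinreb amide (2S)-3-(benzyloxy)-2-hydroxy-N-methoxy-N-methylpropanamide F1. Excess (E)-prop-1-enylmagnesium bromide (THF, −78 → 0 °C) would then give the α'-hydroxy enone (2S,4E)-1-(benzyloxy)-2-hydroxyhex-4-en-3-one F2. Acid-catalysed 5-endo oxa-Michael closure (camphorsulfonic acid, CH2Cl2) proceeds through the protonated enone and is reversible, so it is expected to settle on the 2,5-cis ketone 7, which is isolated here. L-Selectride (THF, −78 °C) should attack 7 opposite both substituents and give 8, where the fallback comes back to the route.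

Step 14. Ionic bromination of the electron-rich arene or of C4, or double bromination of the methyl group, may compete with the radical chain. The fallback replaces radical halogenation by allylic oxidation. It sets out from 22: SeO2 (dioxane, reflux) would give 6,8-bis{[tert-butyl(dimethyl)silyl]oxy}-5-chloro-1-oxo-1H-isochromene-3-carbaldehyde F3. NaBH4 (THF/EtOH, −20 °C) would give 6,8-bis{[tert-butyl(dimethyl)silyl]oxy}-5-chloro-3-(hydroxymethyl)-1H-isochromen-1-one F4. An Appel reaction (CBr4, PPh3, CH2Cl2, 0 °C) would give 23, where the fallback comes back.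

Step 16. The delocalised phosphonate anion may react sluggishly or erode (E) selectivity, and the base may attack the lactone or the aryl silyl ethers. The fallback forms the central C–C single bond of the diene by cross-coupling of two geometrically defined alkenes. It sets out from 12 and 22. From 12, Dess–Martin oxidation to aldehyde 14 (isolated in this variant) and Takai olefination (CHI3, CrCl2, THF, 0 °C) would give tert-butyl({(2S,3R,5R)-2-[(E)-2-iodoethenyl]-5-methyloxolan-3-yl}oxy)dimethylsilane F5. From 22, SeO2 oxidation to the aldehyde F3 (as in the fallback to step 14) and boryl olefination (Cl2CHB(pin), CrCl2, LiI, THF) would give 6,8-bis{[tert-butyl(dimethyl)silyl]oxy}-5-chloro-3-[(E)-2-(4,4,5,5-tetramethyl-1,3,2-dioxaborolan-2-yl)ethenyl]-1H-isochromen-1-one F6. Suzuki–Miyaura coupling of F5 and F6 (Pd(PPh3)4, aq K3PO4, THF, rt) should retain both alkene geometries and give 25, where the fallback comes back.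

Further compounds
F1 | step 4 | (2S)-3-(benzyloxy)-2-hydroxy-N-methoxy-N-methylpropanamide | CON(C)C(=O)[C@@H](O)COCc1ccccc1
F2 | step 4 | (2S,4E)-1-(benzyloxy)-2-hydroxyhex-4-en-3-one | C/C=C/C(=O)[C@@H](O)COCc1ccccc1
F3 | step 14 | 6,8-bis{[tert-butyl(dimethyl)silyl]oxy}-5-chloro-1-oxo-1H-isochromene-3-carbaldehyde | O=Cc1cc2c(Cl)c(O[Si](C)(C)C(C)(C)C)cc(O[Si](C)(C)C(C)(C)C)c2c(=O)o1
F4 | step 14 | 6,8-bis{[tert-butyl(dimethyl)silyl]oxy}-5-chloro-3-(hydroxymethyl)-1H-isochromen-1-one | OCc1cc2c(Cl)c(O[Si](C)(C)C(C)(C)C)cc(O[Si](C)(C)C(C)(C)C)c2c(=O)o1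
F5 | step 16 | tert-butyl({(2S,3R,5R)-2-[(E)-2-iodoethenyl]-5-methyloxolan-3-yl}oxy)dimethylsilane | C[C@@H]1C[C@@H](O[Si](C)(C)C(C)(C)C)[C@H](/C=C/I)O1
F6 | step 16 | 6,8-bis{[tert-butyl(dimethyl)silyl]oxy}-5-chloro-3-[(E)-2-(4,4,5,5-tetramethyl-1,3,2-dioxaborolan-2-yl)ethenyl]-1H-isochromen-1-one | CC1(C)OB(/C=C/c2cc3c(Cl)c(O[Si](C)(C)C(C)(C)C)cc(O[Si](C)(C)C(C)(C)C)c3c(=O)o2)OC1(C)C
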